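**Plan**

- Retrosynthesis: the O4' benzyl ether is removed last. Ring A is then opened at C4a–C5, because C5–OH lies para to C8–OMe with C7–OMe and C6–H between them; this is the pattern produced when a 3,4-dimethoxycyclobut-2-enone carrying the 4-pyranone (ring C) on C4 is ring-expanded.
- Two further cuts: C8–C8a (a pyranone C6 carbanion adding to the ketone carbonyl of methyl semisquarate) and C2–C1' (Suzuki coupling of 2-bromo-3-methoxy-4-pyranone with the ring-B boronate).
- Forward order: ring B boronate and the intact pyranone ring C are joined first, the four-carbon squarate unit is attached at pyranone C6, ring A is closed last by thermolysis, and hydrogenolysis frees O4'.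
- Stereochemistry: the target has no stereocentre and no stereogenic double bond. The only stereochemical events are a racemic cyclobutenone C4 centre, destroyed in the key step, and the outward rotation of the C4 methoxy group during ring opening.

Key step: step 11

Remark: because the target is achiral, "single enantiomer" is met by the constitution alone; compounds 11, 14, 15 and 17 are racemic and lose their stereocentre later. Pyromeconic acid, bought as such, replaces kojic acid as the ring-C source so that the pyranone C6–H can be metalated directly.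

**Route**

Step 1
Reactants: 1 4-bromo-3-methoxyphenol
Product: 2 4-(benzyloxy)-1-bromo-2-methoxybenzene
Conditions: BnBr, K2CO3, DMF, 25 °C
Reagents that add atoms: benzyl bromide, BrCc1ccccc1
Why: Williamson ether synthesis of the phenoxide with a benzylic bromide; the benzyl ether should survive the organometallic and thermal steps and is cleaved by hydrogenolysis at the end.

Step 2
Reactants: 2 4-(benzyloxy)-1-bromo-2-methoxybenzene
Product: 3 2-[4-(benzyloxy)-2-methoxyphenyl]-4,4,5,5-tetramethyl-1,3,2-dioxaborolane
Conditions: B2pin2, Pd(dppf)Cl2 (3 mol %), KOAc, 1,4-dioxane, 90 °C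
Reagents that add atoms: bis(pinacolato)diboron, CC1(C)OB(OC1(C)C)B1OC(C)(C)C(C)(C)O1
Why: Miyaura borylation of an electron-rich aryl bromide; the pinacol ester is chosen because it resists protodeboronation better than the free 2,4-dialkoxyphenylboronic acid.

Step 3
Reactants: 4 pyromeconic acid (3-hydroxy-4H-pyran-4-one)
Product: 5 2-bromo-3-hydroxy-4H-pyran-4-one
Conditions: NBS (1.0 equiv), MeCN, 0 → 25 °C
Reagents that add atoms: N-bromosuccinimide, O=C1CCC(=O)N1Br
Why: electrophilic bromination of the enolic 3-hydroxy-4-pyranone should occur at C2, the enol β-carbon next to the hydroxyl, as in the 6-bromination of kojic acid.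

Step 4
Reactants: 5 2-bromo-3-hydroxy-4H-pyran-4-one
Product: 6 2-bromo-3-methoxy-4H-pyran-4-one
Conditions: MeI, K2CO3, acetone, 40 °C
Reagents that add atoms: iodomethane, CI
Why: Williamson O-methylation of the acidic enolic hydroxyl under mild carbonate conditions that leave the vinylogous acyl bromide untouched.

Step 5
Reactants: 6 2-bromo-3-methoxy-4H-pyran-4-one; 3 2-[4-(benzyloxy)-2-methoxyphenyl]-4,4,5,5-tetramethyl-1,3,2-dioxaborolane
Product: 7 2-[4-(benzyloxy)-2-methoxyphenyl]-3-methoxy-4H-pyran-4-one
Conditions: Pd(dppf)Cl2 (5 mol %), K3PO4, 1,4-dioxane/H2O (9:1), 80 °C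
Reagents that add atoms: none
Why: Suzuki–Miyaura coupling; the 2-bromo-4-pyranone is a vinylogous acyl bromide that adds oxidatively to Pd(0) with ease, and the phosphate base is mild enough to spare the pyranone ring.

Step 6
Reactants: 7 2-[4-(benzyloxy)-2-methoxyphenyl]-3-methoxy-4H-pyran-4-one
Product: 9 2-[4-(benzyloxy)-2-methoxyphenyl]-6-iodo-3-methoxy-4H-pyran-4-one, via pyranonylzinc chloride 8 (not isolated)
Conditions: TMPZnCl·LiCl (1.2 equiv), THF, 25 °C; then I2, 0 °C
Reagents that add atoms: iodine, II
Why: deprotonative zincation with a TMP zinc amide should remove the most acidic ring proton, C6–H next to the ring oxygen, as in the C2 zincation of chromones and 4-pyranones, and the weak base leaves C5–H, the ring-B protons and the benzylic CH2 alone; iodolysis of the C–Zn bond then gives the iodide.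

Step 7
Reactants: 10 dimethyl squarate
Product: 11 4-hydroxy-2,3-dimethoxycyclobut-2-en-1-one (racemic)
Conditions: LiAlH(Ot-Bu)3 (1.05 equiv), THF, −78 °C; H2O
Reagents that add atoms: none
Why: 1,2-reduction by a bulky alkoxyaluminium hydride of one of the two equivalent carbonyls; it should stop there because the remaining carbonyl is a deactivated vinylogous ester.

Step 8
Reactants: 11 4-hydroxy-2,3-dimethoxycyclobut-2-en-1-one
Product: 12 methyl semisquarate (3-methoxycyclobut-3-ene-1,2-dione)
Conditions: conc. HCl (cat.), CH2Cl2, 25 °C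
Reagents that add atoms: none
Why: acid-catalysed allylic transposition with loss of methanol (ionisation of the allylic alcohol to a methoxy-stabilised cyclobutenyl cation, capture by water at the methoxy-bearing terminus, collapse to the ketone), the standard conversion of 4-hydroxy-2,3-dialkoxycyclobutenones into 3-alkoxycyclobutene-1,2-diones.

Step 9
Reactants: 9 2-[4-(benzyloxy)-2-methoxyphenyl]-6-iodo-3-methoxy-4H-pyran-4-one; 12 methyl semisquarate
Product: 14 4-{6-[4-(benzyloxy)-2-methoxyphenyl]-5-methoxy-4-oxo-4H-pyran-2-yl}-4-hydroxy-3-methoxycyclobut-2-en-1-one (racemic), via pyranonylmagnesium chloride 13 (not isolated)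
Conditions: i-PrMgCl·LiCl (1.05 equiv), THF, −78 °C; cannulate into 12, THF, −78 °C; aq. NH4Cl
Reagents that add atoms: none
Why: iodine–magnesium exchange with the turbo-Grignard reagent is fast at −78 °C on this electron-poor sp2 iodide and should outrun attack on the pyranone, and the resulting Grignard reagent should add 1,2 to the carbonyl of 12 next to the methoxy-bearing carbon, the only ketone-like carbonyl since the other is a vinylogous ester, giving the tertiary alcohol as a racemate.

Step 10
Reactants: 14 4-{6-[4-(benzyloxy)-2-methoxyphenyl]-5-methoxy-4-oxo-4H-pyran-2-yl}-4-hydroxy-3-methoxycyclobut-2-en-1-one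
Product: 15 4-{6-[4-(benzyloxy)-2-methoxyphenyl]-5-methoxy-4-oxo-4H-pyran-2-yl}-3,4-dimethoxycyclobut-2-en-1-one (racemic)
Conditions: MeI, Ag2O, 4 Å MS, MeCN, 25 °C, dark
Reagents that add atoms: iodomethane, CI
Why: Purdie methylation (Ag2O/MeI) etherifies the tertiary hydroxyl under essentially neutral conditions, which avoids base-induced opening of the strained hydroxycyclobutenone and is the usual way to cap 4-hydroxycyclobutenones before thermolysis.

Step 11
Reactants: 15 4-{6-[4-(benzyloxy)-2-methoxyphenyl]-5-methoxy-4-oxo-4H-pyran-2-yl}-3,4-dimethoxycyclobut-2-en-1-one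
Product: 18 4'-(benzyloxy)-5-hydroxy-3,7,8,2'-tetramethoxyflavone, via (Z)-dienylketene 16 (not isolated), via 4aH-chromene-4,5-dione 17 (not isolated)
Conditions: PhMe (0.02 M, degassed), 110 °C, Ar
Reagents that add atoms: none
Why: Heating should break the C1–C4 bond of the cyclobutenone in a conrotatory 4π ring opening to the vinylketene 16, whose electrophilic ketene carbon then bonds to the nucleophilic C3 of the pyranone (α to the carbonyl, β to the ring oxygen) in a 6π electrocyclisation to give dienone 17, and enolisation of the ring-fusion hydrogen delivers the aromatic, hydrogen-bonded 5-hydroxyl. The closest known reaction is the Moore ring expansion of 4-aryl-, 4-heteroaryl- and 4-alkenyl-4-alkoxycyclobutenones to para-alkoxyphenols. The benzenoid A ring is the one ring formed; it closes by a thermal disrotatory 6π electrocyclisation that makes C4a–C5, and the former ketone carbon becomes C5–OH, the ring CH becomes C6, and the two methoxy carbons become C7 and C8. No stereocentre remains in the product, since the C4a centre of 17 is lost on tautomerisation. Two selectivities are needed: torquoselectivity, secured because the donor methoxy group on C4 rotates outward and so places the pyranone cis to the ketene, and site selectivity, secured because attack by the ring oxygen would only give a zwitterion that reverts whereas attack at C3 is made irreversible by aromatisation. The placement of C8–OMe and C7–OMe was already fixed by the regiochemistry of the addition in step 9.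

Step 12
Reactants: 18 4'-(benzyloxy)-5-hydroxy-3,7,8,2'-tetramethoxyflavone
Product: 19 5,4'-dihydroxy-3,7,8,2'-tetramethoxyflavone
Conditions: H2 (1 atm), 10% Pd/C, EtOAc/MeOH, 25 °C
Reagents that add atoms: none
Why: hydrogenolysis of the benzyl aryl ether over palladium; the tetrasubstituted flavone C2=C3 bond, the methyl ethers and the chelated 5-hydroxyl should be inert at 1 atm and room temperature.

**Compound list**

1 | 4-bromo-3-methoxyphenol | COc1cc(O)ccc1Br | starting material
2 | 4-(benzyloxy)-1-bromo-2-methoxybenzene | COc1cc(OCc2ccccc2)ccc1Br | intermediate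
3 | 2-[4-(benzyloxy)-2-methoxyphenyl]-4,4,5,5-tetramethyl-1,3,2-dioxaborolane | COc1cc(OCc2ccccc2)ccc1B1OC(C)(C)C(C)(C)O1 | intermediate
4 | pyromeconic acid (3-hydroxy-4H-pyran-4-one) | O=c1ccocc1O | starting material
5 | 2-bromo-3-hydroxy-4H-pyran-4-one | O=c1ccoc(Br)c1O | intermediate
6 | 2-bromo-3-methoxy-4H-pyran-4-one | COc1c(Br)occc1=O | intermediate
7 | 2-[4-(benzyloxy)-2-methoxyphenyl]-3-methoxy-4H-pyran-4-one | COc1cc(OCc2ccccc2)ccc1-c1occc(=O)c1OC | intermediate
8 | {6-[4-(benzyloxy)-2-methoxyphenyl]-5-methoxy-4-oxo-4H-pyran-2-yl}zinc chloride (not isolated) | COc1cc(OCc2ccccc2)ccc1-c1oc([Zn]Cl)cc(=O)c1OC | intermediate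
9 | 2-[4-(benzyloxy)-2-methoxyphenyl]-6-iodo-3-methoxy-4H-pyran-4-one | COc1cc(OCc2ccccc2)ccc1-c1oc(I)cc(=O)c1OC | intermediate
10 | dimethyl squarate (3,4-dimethoxycyclobut-3-ene-1,2-dione) | COC1=C(OC)C(=O)C1=O | starting material
11 | 4-hydroxy-2,3-dimethoxycyclobut-2-en-1-one (racemic) | COC1=C(OC)C(O)C1=O | intermediate
12 | methyl semisquarate (3-methoxycyclobut-3-ene-1,2-dione) | COC1=CC(=O)C1=O | intermediate
13 | {6-[4-(benzyloxy)-2-methoxyphenyl]-5-methoxy-4-oxo-4H-pyran-2-yl}magnesium chloride (not isolated) | COc1cc(OCc2ccccc2)ccc1-c1oc([Mg]Cl)cc(=O)c1OC | intermediate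
14 | 4-{6-[4-(benzyloxy)-2-methoxyphenyl]-5-methoxy-4-oxo-4H-pyran-2-yl}-4-hydroxy-3-methoxycyclobut-2-en-1-one (racemic) | O=C1C=C(OC)C1(O)c1cc(=O)c(OC)c(-c2ccc(OCc3ccccc3)cc2OC)o1 | intermediate
15 | 4-{6-[4-(benzyloxy)-2-methoxyphenyl]-5-methoxy-4-oxo-4H-pyran-2-yl}-3,4-dimethoxycyclobut-2-en-1-one (racemic) | O=C1C=C(OC)C1(OC)c1cc(=O)c(OC)c(-c2ccc(OCc3ccccc3)cc2OC)o1 | intermediate
16 | (3Z)-4-{6-[4-(benzyloxy)-2-methoxyphenyl]-5-methoxy-4-oxo-4H-pyran-2-yl}-3,4-dimethoxybuta-1,3-dien-1-one (not isolated) | O=C=C/C(OC)=C(OC)\c1cc(=O)c(OC)c(-c2ccc(OCc3ccccc3)cc2OC)o1 | intermediate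
17 | 2-[4-(benzyloxy)-2-methoxyphenyl]-3,7,8-trimethoxy-4aH-chromene-4,5-dione (racemic, not isolated) | COC1=CC(=O)C2C(=O)C(OC)=C(c3ccc(OCc4ccccc4)cc3OC)OC2=C1OC | intermediate
18 | 4'-(benzyloxy)-5-hydroxy-3,7,8,2'-tetramethoxyflavone | COc1cc(OCc2ccccc2)ccc1-c1oc2c(OC)c(OC)cc(O)c2c(=O)c1OC | intermediate
19 | 5,4'-dihydroxy-3,7,8,2'-tetramethoxyflavone | COc1cc(O)ccc1-c1oc2c(OC)c(OC)cc(O)c2c(=O)c1OC | target

**Step count and risks**

Total step count: 12. Longest linear sequence: 8 steps (steps 1, 2, 5, 6, 9, 10, 11, 12; the pyranone branch through steps 3 and 4 is equally long).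

The three steps most likely to fail, in order of risk:

Step 9. The exchange reagent may add in conjugate fashion to the pyranone, the magnesiated pyranone may attack unreacted iodide, or the nucleophile may attack the methoxy-bearing carbon of 12 with loss of methoxide instead of adding to the carbonyl. The fallback sets out from 7 and avoids both the iodide and any alkylmagnesium reagent. Deprotonation of 7 at C6 with LiTMP in THF at −78 °C, following the known C2 lithiation of chromones, should give the 6-lithio derivative {6-[4-(benzyloxy)-2-methoxyphenyl]-5-methoxy-4-oxo-4H-pyran-2-yl}lithium F1. This is transmetalated at once with anhydrous CeCl3 to the dichlorocerium reagent {6-[4-(benzyloxy)-2-methoxyphenyl]-5-methoxy-4-oxo-4H-pyran-2-yl}cerium dichloride F2. Organocerium reagents are weakly basic and strongly oxophilic and add 1,2 to conjugated and hindered ketones, so reaction with 12 at −78 °C and an NH4Cl quench should give 14, where the route is rejoined.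

Step 11. The ketene may revert or oligomerise faster than it closes onto the cross-conjugated C2=C3 bond of the pyranone, or the material may decompose at the temperature needed. The fallback gives up the ring expansion and builds the flavone by the classical diketone route. It sets out from 2.
- Palladium-catalysed methoxycarbonylation of 2 (CO, MeOH, Et3N, Pd(OAc)2/dppf, DMF, 80 °C) should give methyl 4-(benzyloxy)-2-methoxybenzoate F3.
- Commercial 1,2,3,5-tetramethoxybenzene is acylated with methoxyacetyl chloride and AlCl3 (CH2Cl2, 0 → 25 °C), a Friedel–Crafts acylation with chelation-driven loss of the crowded ortho methyl group, to give 1-(2-hydroxy-3,4,6-trimethoxyphenyl)-2-methoxyethan-1-one F4.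
- The dianion of F4 (LiHMDS, THF, −78 → 25 °C) is C-acylated by F3 in a crossed Claisen condensation to 1-[4-(benzyloxy)-2-methoxyphenyl]-3-(2-hydroxy-3,4,6-trimethoxyphenyl)-2-methoxypropane-1,3-dione F5.
- Cyclodehydration (TsOH, toluene, reflux) gives 4'-(benzyloxy)-3,5,7,8,2'-pentamethoxyflavone F6.
- BCl3 in CH2Cl2 (−78 → 0 °C) should remove the chelated 5-O-methyl group and the benzyl ether together, so the fallback rejoins the route at 19.

Step 10. The strained β-hydroxy enone may fragment under the silver oxide conditions, or the hindered tertiary hydroxyl may be etherified incompletely. The fallback sets out from 14 and moves the methylation to after the ring expansion. Thermolysis of 14 itself (degassed toluene, 110 °C), the hydroxy version of the same ring expansion, should give the hydroquinone-type 4'-(benzyloxy)-5,8-dihydroxy-3,7,2'-trimethoxyflavone F7. Kept under argon, F7 is methylated with Me2SO4 (1.1 equiv) and K2CO3 in acetone. The free 8-hydroxyl should react while the 5-hydroxyl, hydrogen-bonded to the C4 carbonyl, stays untouched, giving 18, where the route is rejoined.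

**Further compounds**

F1 | step 9 | {6-[4-(benzyloxy)-2-methoxyphenyl]-5-methoxy-4-oxo-4H-pyran-2-yl}lithium | COc1cc(OCc2ccccc2)ccc1-c1oc([Li])cc(=O)c1OC
F2 | step 9 | {6-[4-(benzyloxy)-2-methoxyphenyl]-5-methoxy-4-oxo-4H-pyran-2-yl}cerium dichloride | COc1cc(OCc2ccccc2)ccc1-c1oc([Ce](Cl)Cl)cc(=O)c1OC
F3 | step 11 | methyl 4-(benzyloxy)-2-methoxybenzoate | COC(=O)c1ccc(OCc2ccccc2)cc1OC
F4 | step 11 | 1-(2-hydroxy-3,4,6-trimethoxyphenyl)-2-methoxyethan-1-one | COCC(=O)c1c(O)c(OC)c(OC)cc1OC
F5 | step 11 | 1-[4-(benzyloxy)-2-methoxyphenyl]-3-(2-hydroxy-3,4,6-trimethoxyphenyl)-2-methoxypropane-1,3-dione (racemic) | COc1cc(OCc2ccccc2)ccc1C(=O)C(OC)C(=O)c1c(O)c(OC)c(OC)cc1OC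
F6 | step 11 | 4'-(benzyloxy)-3,5,7,8,2'-pentamethoxyflavone | COc1cc(OCc2ccccc2)ccc1-c1oc2c(OC)c(OC)cc(OC)c2c(=O)c1OC
F7 | step 10 | 4'-(benzyloxy)-5,8-dihydroxy-3,7,2'-trimethoxyflavone | COc1cc(OCc2ccccc2)ccc1-c1oc2c(O)c(OC)cc(O)c2c(=O)c1OC
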